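Both carbocyclic rings of the 6,8'-bicoumarin (C4a–C8a and C4a'–C8a'; primes mark the C8'-linked half) are dissolved while the C6–C8' bond is kept. C6 is flanked by C7–O and C5–CH3, the signature of a 1,3-dioxygenated diene terminus. C8' is flanked by C7'–O and C8a'–O, the signature of an inner diene carbon. The axis can thus be laid down as a plain sp3–sp3 bond by acetoacetate alkylation. The precursor is an open-chain, cross-conjugated tris(silyloxy) bis-diene. Heated with two molecules of methyl but-2-ynoate, it should undergo two polarity-matched [4+2] additions and aromatisations in one flask, giving the fully substituted biaryl bis-salicylate. One O-methylation and a double pyranone closure follow.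

Key step: step 4

Assumption: the target SMILES carries no descriptor for the C6–C8' axis, so the racemate is the goal.
Remark: compound 3 is a masked 1,4-dicarbonyl compound that acid would convert into a furan, so everything before the cycloaddition is kept basic or neutral. The methanol liberated in the key step is trapped in situ so that it cannot destroy the second diene.

Step 1
Reactants: 1 methyl acetoacetate; 2 methyl (E)-4-bromo-3-methoxybut-2-enoate
Product: 3 dimethyl (E)-2-acetyl-4-methoxyhex-4-enedioate (racemic at C2)
Conditions: 1 (1.5 equiv), NaH (1.1 equiv), THF, 0 °C; then 2 (1.0 equiv), 0 °C → rt; pH 7 phosphate buffer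
Reagents that add atoms: none
Why: Acetoacetic ester alkylation (SN2), in which the soft sodium enolate displaces the primary allylic-type bromide at carbon, excess 1 suppresses double alkylation, the new C2 stereocentre forms racemic and is erased in step 2, and the neutral work-up avoids Paal–Knorr-type furan formation.

Step 2
Reactants: 3 dimethyl (E)-2-acetyl-4-methoxyhex-4-enedioate
Product: 4 dimethyl (4E)-4-methoxy-2-[1-(trimethylsilyloxy)ethylidene]hex-4-enedioate (enol ether geometry not controlled)
Conditions: Me3SiCl (1.6 equiv), Et3N (1.8 equiv), toluene, rt, 48–72 h; filter under Ar, concentrate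
Reagents that add atoms: chlorotrimethylsilane, C[Si](C)(C)Cl
Why: O-Silylation of a β-keto ester enol with an amine base, the usual first stage on the way to 1,3-bis(silyloxy)dienes, is known for 2-alkyl acetoacetates, leaves the vinylogous carbonate untouched and keeps the medium basic so that the furan pathway stays closed.

Step 3
Reactants: 4 dimethyl (4E)-4-methoxy-2-[1-(trimethylsilyloxy)ethylidene]hex-4-enedioate
Product: 5 5,7-dimethoxy-3-[methoxy(trimethylsilyloxy)methylidene]-2,7-bis(trimethylsilyloxy)hepta-1,4,6-triene (tris-O-silyl bis-diene of 3, geometric isomers)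
Conditions: LiN(i-Pr)2 (LDA, 2.4 equiv), THF, −78 °C, 1 h; Me3SiCl (2.8 equiv), −78 °C → rt; pentane, filter under Ar, concentrate; used crude
Reagents that add atoms: chlorotrimethylsilane, C[Si](C)(C)Cl
Why: Silyl ketene acetal formation by kinetic γ-deprotonation of two vinylogous esters (the doubly allylic CH2 next to the methoxy enoate and the CH3 of the silyloxy enoate) and O-silylation of the dienolates, the same operation that turns 3-methoxy- and 3-silyloxycrotonates into their 1-silyloxydienes; no stereocentre is formed.

Step 4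
Reactants: 5 tris-O-silyl bis-diene; 6 methyl but-2-ynoate (two molecules are taken up)
Product: 11 methyl 2,4-dihydroxy-3-[4-hydroxy-6-methoxy-3-(methoxycarbonyl)-2-methylphenyl]-6-methylbenzoate, via first cyclohexadiene adduct 7 (not isolated), via dienyl resorcylate 8 (not isolated), via second cyclohexadiene adduct 9 (not isolated), via tris-silyl biaryl 10 (not isolated)
Conditions: 6 (8 equiv, neat), MeC(OSiMe3)=NSiMe3 (BSA, 3 equiv), BHT (cat.), sealed tube, Ar, 110 °C then 140 °C; evaporate; 1 M HCl, THF, rt
Reagents that add atoms: methyl but-2-ynoate (compound 6), CC#CC(=O)OC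
Why: Proposed new method: each donor-rich diene of 5 should add to the acceptor-polarised triple bond of 6 by a strongly asynchronous [4+2] cycloaddition (at the limit a vinylogous Mukaiyama–Michael addition followed by ring closure), after which the mixed ketal carbon of each 1,4-cyclohexadiene (7, 9) gives up its methoxy group together with the ring hydrogen opposite to it, so that 8 and then 10 are formed. The closest known reaction type is the Diels–Alder–aromatisation of single 1-methoxy-1,3-bis(silyloxy)butadienes and 1,3-dimethoxy-1-silyloxybutadienes with acetylenic esters to resorcylates; running it twice on one cross-conjugated bis-diene, with the second diene already carrying the first ring, has no precedent. Both rings close in the intermolecular [4+2] mode: the primed ring, expected first because its diene ends in an unsubstituted CH2, through C6'–C5' (diene CH2 to alkyne β-carbon) and C8a'–C4a' (ketene acetal carbon to α-carbon), the unprimed ring through C6–C5 and C8a–C4a in the same sense, while C6–C8' is the bond made in step 1. No stereocentre survives, because the sp3 carbons of 7 and 9 become aromatic, and the hindered axis is formed as the racemate. The step needs head-to-tail regiochemistry twice and no reaction at the central diene of 5 (C4=C3–C2=C1 of the parent hexenedioate); the first is secured by matched polarisation (largest HOMO coefficient at each oxygen-activated terminus, largest LUMO coefficient at the β-carbon of 6), the second by both ends of the central diene being fully substituted. BSA converts the liberated methanol into Me3SiOMe before it can protodesilylate the surviving ketene acetal, and the large excess of neat 6 together with the hotter second stage is meant to drive the crowded C6–C5 bond formation.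

Step 5
Reactants: 11 methyl 2,4-dihydroxy-3-[4-hydroxy-6-methoxy-3-(methoxycarbonyl)-2-methylphenyl]-6-methylbenzoate
Product: 12 methyl 2-hydroxy-3-[4-hydroxy-6-methoxy-3-(methoxycarbonyl)-2-methylphenyl]-4-methoxy-6-methylbenzoate
Conditions: MeI (1.05 equiv), K2CO3 (1.1 equiv), acetone, rt
Reagents that add atoms: iodomethane, CI
Why: Williamson etherification with the selectivity established for 2,4-dihydroxybenzoates, since the 7'-hydroxyl para to its ester is the most acidic and the only free one, whereas the 8a- and 8a'-hydroxyls are held in six-membered hydrogen-bond chelates with the ester carbonyls and react far more slowly with one equivalent of MeI.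

Step 6
Reactants: 12 methyl 2-hydroxy-3-[4-hydroxy-6-methoxy-3-(methoxycarbonyl)-2-methylphenyl]-4-methoxy-6-methylbenzoate
Product: 14 4,4',7,7'-tetramethoxy-5,5'-dimethyl-6,8'-bicoumarin (racemic), via bis(phosphoranylideneacetate) 13 (not isolated)
Conditions: Ph3P=C=C=O (3 equiv), xylene, 140 °C, Ar
Reagents that add atoms: (triphenylphosphoranylidene)ketene, O=C=C=P(c1ccccc1)(c1ccccc1)c1ccccc1
Why: Addition–intramolecular Wittig olefination with the cumulated ylide, in which each phenol protonates the ylide carbon and is acylated to the stabilised aryl (phosphoranylidene)acetate 13, whose ylide carbon then olefinates the neighbouring ester carbonyl in a six-membered closure; this is the known conversion of methyl salicylates into 4-methoxycoumarins, so each C4–OCH3 comes from the ester itself.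

Compound list
1 | methyl acetoacetate | CC(=O)CC(=O)OC | starting material
2 | methyl (E)-4-bromo-3-methoxybut-2-enoate | COC(=O)/C=C(/OC)CBr | starting material
3 | dimethyl (E)-2-acetyl-4-methoxyhex-4-enedioate (racemic, C2 labile) | COC(=O)/C=C(/OC)CC(C(C)=O)C(=O)OC | intermediate
4 | dimethyl (4E)-4-methoxy-2-[1-(trimethylsilyloxy)ethylidene]hex-4-enedioate (enol ether geometry not controlled) | COC(=O)/C=C(/OC)CC(C(=O)OC)=C(C)O[Si](C)(C)C | intermediate
5 | 5,7-dimethoxy-3-[methoxy(trimethylsilyloxy)methylidene]-2,7-bis(trimethylsilyloxy)hepta-1,4,6-triene (geometric isomers) | COC(O[Si](C)(C)C)=CC(OC)=CC(C(O[Si](C)(C)C)=C)=C(OC)O[Si](C)(C)C | intermediate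
6 | methyl but-2-ynoate | CC#CC(=O)OC | starting material
7 | methyl 5-[2,4-dimethoxy-4-(trimethylsilyloxy)buta-1,3-dien-1-yl]-6-methoxy-2-methyl-4,6-bis(trimethylsilyloxy)cyclohexa-1,4-diene-1-carboxylate (isomer mixture) | COC(=O)C1=C(C)CC(O[Si](C)(C)C)=C(C=C(OC)C=C(OC)O[Si](C)(C)C)C1(OC)O[Si](C)(C)C | intermediate
8 | methyl 3-[2,4-dimethoxy-4-(trimethylsilyloxy)buta-1,3-dien-1-yl]-6-methyl-2,4-bis(trimethylsilyloxy)benzoate (geometric isomers) | COC(=O)c1c(C)cc(O[Si](C)(C)C)c(C=C(OC)C=C(OC)O[Si](C)(C)C)c1O[Si](C)(C)C | intermediate
9 | methyl 3-[3-(methoxycarbonyl)-4-methyl-2,6-bis(trimethylsilyloxy)phenyl]-4,6-dimethoxy-2-methyl-6-(trimethylsilyloxy)cyclohexa-1,4-diene-1-carboxylate (diastereomer mixture) | COC(=O)C1=C(C)C(c2c(O[Si](C)(C)C)cc(C)c(C(=O)OC)c2O[Si](C)(C)C)C(OC)=CC1(OC)O[Si](C)(C)C | intermediate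
10 | methyl 3-[6-methoxy-3-(methoxycarbonyl)-2-methyl-4-(trimethylsilyloxy)phenyl]-6-methyl-2,4-bis(trimethylsilyloxy)benzoate | COC(=O)c1c(O[Si](C)(C)C)cc(OC)c(c1C)-c1c(O[Si](C)(C)C)cc(C)c(C(=O)OC)c1O[Si](C)(C)C | intermediate
11 | methyl 2,4-dihydroxy-3-[4-hydroxy-6-methoxy-3-(methoxycarbonyl)-2-methylphenyl]-6-methylbenzoate | COC(=O)c1c(O)cc(OC)c(c1C)-c1c(O)cc(C)c(C(=O)OC)c1O | intermediate
12 | methyl 2-hydroxy-3-[4-hydroxy-6-methoxy-3-(methoxycarbonyl)-2-methylphenyl]-4-methoxy-6-methylbenzoate | COC(=O)c1c(O)cc(OC)c(c1C)-c1c(OC)cc(C)c(C(=O)OC)c1O | intermediate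
13 | bis[(triphenylphosphoranylidene)acetate] of 12 | COC(=O)c1c(OC(=O)C=P(c2ccccc2)(c2ccccc2)c2ccccc2)cc(OC)c(c1C)-c1c(OC)cc(C)c(C(=O)OC)c1OC(=O)C=P(c1ccccc1)(c1ccccc1)c1ccccc1 | intermediate
14 | 4,4',7,7'-tetramethoxy-5,5'-dimethyl-6,8'-bicoumarin (racemic axis) | COc1cc2oc(=O)cc(OC)c2c(C)c1-c1c(OC)cc(C)c2c(OC)cc(=O)oc12 | target

Total step count: 6. Longest linear sequence: 6 steps (1 and 2 to 14).

Steps most likely to fail

**1. Step 4 (the one step beyond known chemistry).**
- After the first benzannulation, the terminus of the remaining diene is flanked by a 2,6-dioxygenated aryl group, so the second addition may stall.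
- Geometric isomers of the bis-diene whose chain substituent points inward cannot reach the s-cis geometry.
- At the temperatures the sluggish ynoate needs, silyl migration, protodesilylation, or loss of silanol in place of methanol may compete.

The fallback uses known chemistry, sets out from 1 and comes back to the route at 12. The biaryl bond is made by Suzuki–Miyaura coupling of two orsellinate halves. One-flask Claisen–aldol self-condensation of 1 (NaH, then n-BuLi, THF, reflux) gives methyl 2,4-dihydroxy-6-methylbenzoate F1. One portion is iodinated under phenolate conditions, which in resorcinols direct to the carbon between the two hydroxyls (I2, NaHCO3, THF–H2O, 0 °C). This gives methyl 2,4-dihydroxy-3-iodo-6-methylbenzoate F2, which is permethylated (MeI, K2CO3, DMF) to methyl 3-iodo-2,4-dimethoxy-6-methylbenzoate F3. The other portion is permethylated to methyl 2,4-dimethoxy-6-methylbenzoate F4. It is then iodinated para to the 2-methoxy group (N-iodosuccinimide, cat. CF3CO2H, MeCN) to methyl 3-iodo-4,6-dimethoxy-2-methylbenzoate F5. Iodine–magnesium exchange (i-PrMgCl·LiCl, THF, −20 °C) and quenching with 2-isopropoxy-4,4,5,5-tetramethyl-1,3,2-dioxaborolane give methyl 4,6-dimethoxy-2-methyl-3-(4,4,5,5-tetramethyl-1,3,2-dioxaborolan-2-yl)benzoate F6. Coupling of F3 with F6 (Pd2(dba)3, SPhos, K3PO4, toluene–H2O, 100 °C) gives methyl 3-[4,6-dimethoxy-3-(methoxycarbonyl)-2-methylphenyl]-2,4-dimethoxy-6-methylbenzoate F7. BCl3 (CH2Cl2, −78 → 0 °C) then removes only the two methyl ethers that chelate to the ester carbonyls and gives 12.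

**2. Step 3.**
- The second enolisation may remain incomplete once the first dienolate is in place.
- C-silylation may compete with O-silylation.
- The tris-silyl compound may hydrolyse during the non-aqueous isolation.

The fallback sets out from 4 and comes back to the route at 10. The bis-diene is never made. The two rings are built one after the other, each by the known single-diene benzannulation, in the order that avoids bond formation next to an aryl group. Only the more acidic doubly allylic CH2 of 4 is deprotonated (LiN(i-Pr)2, 1.05 equiv, THF, −78 °C; Me3SiCl), giving methyl 4,6-dimethoxy-6-(trimethylsilyloxy)-2-[1-(trimethylsilyloxy)ethylidene]hexa-3,5-dienoate F8. Cycloaddition–aromatisation with 6 under the conditions of step 4, followed by dilute acid, gives methyl 6-hydroxy-4-methoxy-3-(1-methoxy-1,3-dioxobutan-2-yl)-2-methylbenzoate F9. Me3SiCl/Et3N gives methyl 4-methoxy-3-[1-methoxy-1-oxo-3-(trimethylsilyloxy)but-2-en-2-yl]-2-methyl-6-(trimethylsilyloxy)benzoate F10. LiN(i-Pr)2/Me3SiCl then gives methyl 4-methoxy-3-[1-methoxy-1,3-bis(trimethylsilyloxy)buta-1,3-dien-2-yl]-2-methyl-6-(trimethylsilyloxy)benzoate F11. A second benzannulation with 6 gives 10, which the acid work-up of step 4 turns into 11.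

**3. Step 6.**
- Both ester carbonyls carry two ortho substituents and are twisted out of the ring plane, so the intramolecular olefination may stop at the acyl ylide stage, above all on the primed ring.
- The ylide may be hydrolysed by traces of water during long heating.

The fallback sets out from 12 and comes back to the route at 14. It uses an enolate instead of an ylide. Acetylation (Ac2O, DMAP, pyridine) gives methyl 2-acetoxy-3-[4-acetoxy-6-methoxy-3-(methoxycarbonyl)-2-methylphenyl]-4-methoxy-6-methylbenzoate F12. A double intramolecular Claisen (Dieckmann-type) condensation (LiN(SiMe3)2, THF, −78 → 0 °C) gives 4,4'-dihydroxy-7,7'-dimethoxy-5,5'-dimethyl-6,8'-bicoumarin F13. O-Methylation (Me2SO4, K2CO3, acetone, reflux) gives 14.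

Further compounds
F1 | step 4 | methyl 2,4-dihydroxy-6-methylbenzoate (methyl orsellinate) | COC(=O)c1c(C)cc(O)cc1O
F2 | step 4 | methyl 2,4-dihydroxy-3-iodo-6-methylbenzoate | COC(=O)c1c(C)cc(O)c(I)c1O
F3 | step 4 | methyl 3-iodo-2,4-dimethoxy-6-methylbenzoate | COC(=O)c1c(C)cc(OC)c(I)c1OC
F4 | step 4 | methyl 2,4-dimethoxy-6-methylbenzoate | COC(=O)c1c(C)cc(OC)cc1OC
F5 | step 4 | methyl 3-iodo-4,6-dimethoxy-2-methylbenzoate | COC(=O)c1c(C)c(I)c(OC)cc1OC
F6 | step 4 | methyl 4,6-dimethoxy-2-methyl-3-(4,4,5,5-tetramethyl-1,3,2-dioxaborolan-2-yl)benzoate | COC(=O)c1c(C)c(B2OC(C)(C)C(C)(C)O2)c(OC)cc1OC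
F7 | step 4 | methyl 3-[4,6-dimethoxy-3-(methoxycarbonyl)-2-methylphenyl]-2,4-dimethoxy-6-methylbenzoate | COC(=O)c1c(OC)cc(OC)c(c1C)-c1c(OC)cc(C)c(C(=O)OC)c1OC
F8 | step 3 | methyl 4,6-dimethoxy-6-(trimethylsilyloxy)-2-[1-(trimethylsilyloxy)ethylidene]hexa-3,5-dienoate (geometric isomers) | COC(=O)C(C=C(OC)C=C(OC)O[Si](C)(C)C)=C(C)O[Si](C)(C)C
F9 | step 3 | methyl 6-hydroxy-4-methoxy-3-(1-methoxy-1,3-dioxobutan-2-yl)-2-methylbenzoate (racemic, labile) | COC(=O)c1c(O)cc(OC)c(C(C(C)=O)C(=O)OC)c1C
F10 | step 3 | methyl 4-methoxy-3-[1-methoxy-1-oxo-3-(trimethylsilyloxy)but-2-en-2-yl]-2-methyl-6-(trimethylsilyloxy)benzoate | COC(=O)c1c(O[Si](C)(C)C)cc(OC)c(C(C(=O)OC)=C(C)O[Si](C)(C)C)c1C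
F11 | step 3 | methyl 4-methoxy-3-[1-methoxy-1,3-bis(trimethylsilyloxy)buta-1,3-dien-2-yl]-2-methyl-6-(trimethylsilyloxy)benzoate | COC(=O)c1c(O[Si](C)(C)C)cc(OC)c(C(C(=C)O[Si](C)(C)C)=C(OC)O[Si](C)(C)C)c1C
F12 | step 6 | methyl 2-acetoxy-3-[4-acetoxy-6-methoxy-3-(methoxycarbonyl)-2-methylphenyl]-4-methoxy-6-methylbenzoate | COC(=O)c1c(OC(C)=O)cc(OC)c(c1C)-c1c(OC)cc(C)c(C(=O)OC)c1OC(C)=O
F13 | step 6 | 4,4'-dihydroxy-7,7'-dimethoxy-5,5'-dimethyl-6,8'-bicoumarin | COc1cc2oc(=O)cc(O)c2c(C)c1-c1c(OC)cc(C)c2c(O)cc(=O)oc12
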